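The indane is cut at C3–C3a and at C8–ArB together. C3a lies meta to the oxygens on C5 and C7, so no Friedel–Crafts closure can reach it. It is addressed instead as an aryl triflate made from the third phloroglucinol oxygen. The precursor 13 is acyclic and holds the C1/C2 diad (ArA, ArC), that triflate and an E-alkenyl pinacol boronate spanning C3=C8. Adding the ArB aryllithium to boron and letting palladium trigger a 1,2-shift closes the five-membered ring. The same step sets the neighbouring centres C3 and C8 in one stereospecific anti addition, with boron standing in for the fragile C8 hydroxyl.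

Key step: step 8

Remark on numbering: indane numbering is used for all intermediates. C1 bears ArA (4-oxyphenyl), C2 bears ArC (3,5-dioxyphenyl), and C3 bears C8, the exocyclic carbon with ArB (4-oxyphenyl). C7a is next to C1, C3a is next to C3, and oxygen sits on C5 and C7.

Remark on descriptors: C2 is labelled R up to 17 and S in 18 and 19. Only the ranking of its neighbours changes, not its geometry.

Assumption: 1, 5 and 12 are taken as catalogue compounds, and the MandyPhos enantiomer that matches the substrate bias in step 8 is taken to be (Sp,Sp). If the other hand is the matched one, only the ligand changes.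

Step 1
Reactants: 1 5,7-dihydroxycoumarin
Product: 2 5,7-bis(benzyloxy)-2H-chromen-2-one
Conditions: BnBr, K2CO3, DMF, 60 °C
Reagents that add atoms: benzyl bromide, BrCc1ccccc1
Why: Williamson ether synthesis on the two acidic phenols under anhydrous carbonate leaves the lactone closed, and benzyl is chosen because it survives aryllithium, hydride, chromium(II) and basic peroxide and is removed at the end without acid.

Step 2
Reactants: 2 5,7-bis(benzyloxy)-2H-chromen-2-one; 3 4-benzyloxyphenylboronic acid
Product: 4 (4R)-5,7-bis(benzyloxy)-4-[4-(benzyloxy)phenyl]chroman-2-one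
Conditions: Rh(acac)(C2H4)2 (3 mol %), (R)-Segphos, 3 (excess, in portions), dioxane/H2O 10:1, 60 °C
Reagents that add atoms: none
Why: Hayashi–Miyaura rhodium-catalysed asymmetric 1,4-addition, a reaction type established for coumarins, in which aryl–rhodium inserts the still unsubstituted C3=C4 bond from the face left open by (R)-Segphos and so sets coumarin C4 (indane C1) as R, while the C5 benzyloxy group lies in the ring plane and does not shield the π face.

Step 3
Reactants: 4 (4R)-5,7-bis(benzyloxy)-4-[4-(benzyloxy)phenyl]chroman-2-one; 5 1,3-bis(benzyloxy)-5-bromobenzene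
Product: 8 (3R,4R)-5,7-bis(benzyloxy)-4-[4-(benzyloxy)phenyl]-3-[3,5-bis(benzyloxy)phenyl]chroman-2-one (trans lactone), via lithium enolate 6 (not isolated), via chlorozinc enolate 7 (not isolated)
Conditions: LiHMDS, THF, −78 °C; ZnCl2, −78 °C to rt; 5, Pd(dba)2/Q-Phos (5 mol %), THF, 50 °C; crude product with DBU (10 mol %), toluene, rt
Reagents that add atoms: none
Why: Palladium-catalysed α-arylation of a zinc ester enolate (Buchwald–Hartwig-type enolate arylation under near-neutral conditions), in which the weakly basic zinc enolate avoids ketene-type opening of the aryl lactone, ArC arrives opposite the pseudo-axial C4 aryl group, and the acidic C3–H lets DBU equilibrate the product to the more stable trans lactone, so coumarin C3 (indane C2) is set relative to C4.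

Step 4
Reactants: 8 trans lactone
Product: 9 (2R,3R)-3-[2,4-bis(benzyloxy)-6-hydroxyphenyl]-3-[4-(benzyloxy)phenyl]-2-[3,5-bis(benzyloxy)phenyl]propan-1-ol
Conditions: LiAlH4, THF, 0 °C; Rochelle salt work-up
Reagents that add atoms: none
Why: Hydride reduction of the lactone to the phenol/primary alcohol pair is faster than enolisation at 0 °C, so both stereocentres pass through unchanged and C2 is no longer acidic during the next, basic step.

Step 5
Reactants: 9 phenol–alcohol
Product: 10 3,5-bis(benzyloxy)-2-{(1R,2R)-1-[4-(benzyloxy)phenyl]-2-[3,5-bis(benzyloxy)phenyl]-3-hydroxypropyl}phenyl trifluoromethanesulfonate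
Conditions: PhNTf2, K2CO3, DMF, 0 °C to rt
Reagents that add atoms: N-phenylbis(trifluoromethanesulfonimide), O=S(=O)(N(c1ccccc1)S(=O)(=O)C(F)(F)F)C(F)(F)F
Why: Chemoselective O-sulfonylation, since carbonate deprotonates only the phenol and the mild triflyl donor reacts with the phenoxide but not with the neutral primary alcohol, which turns the former lactone oxygen into the leaving group on C3a.

Step 6
Reactants: 10 triflate alcohol
Product: 11 (2R,3R)-3-[2,4-bis(benzyloxy)-6-(trifluoromethylsulfonyloxy)phenyl]-3-[4-(benzyloxy)phenyl]-2-[3,5-bis(benzyloxy)phenyl]propanal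
Conditions: Dess–Martin periodinane, CH2Cl2, 0 °C to rt; used crude
Reagents that add atoms: none
Why: Dess–Martin oxidation needs no base and runs at or below room temperature, which is the gentlest access to the epimerisable α-aryl aldehyde, and the crude product is carried on at once.

Step 7
Reactants: 11 aldehyde; 12 2-(dichloromethyl)-4,4,5,5-tetramethyl-1,3,2-dioxaborolane
Product: 13 2-[(1E,3R,4R)-4-[2,4-bis(benzyloxy)-6-(trifluoromethylsulfonyloxy)phenyl]-4-[4-(benzyloxy)phenyl]-3-[3,5-bis(benzyloxy)phenyl]but-1-en-1-yl]-4,4,5,5-tetramethyl-1,3,2-dioxaborolane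
Conditions: CrCl2 (8 equiv), LiI (4 equiv), 12 (2 equiv), THF, rt
Reagents that add atoms: none
Why: Takai–Utimoto boryl olefination, whose geminal dichromium reagent is nucleophilic but hardly basic, should give the E-alkenyl boronate (the normal geometry of this reaction) without loss of configuration at C2, and nickel-free chromium(II) does not touch the aryl triflate.

Step 8
Reactants: 13 E-alkenyl boronate triflate; 14 1-benzyloxy-4-bromobenzene
Product: 17 hexabenzyl indane C8-pinacol boronate (1R,2R,3R,8R; 1,2-trans and 2,3-trans), via 4-benzyloxyphenyllithium 15 (not isolated), via lithium boron ate complex 16 (not isolated)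
Conditions: 14, t-BuLi (2 equiv), THF, −78 °C; added to 13 (1 equiv), THF, −78 °C to rt; then NaOTf, Pd(OAc)2 (5 mol %), (Sp,Sp)-MandyPhos (6 mol %), THF (0.02 M), 60 °C
Reagents that add atoms: none
Why: Proposed new method: 15 adds to the vacant boron orbital of 13 at −78 °C far faster than it attacks the sulfonate, and Pd(0)/MandyPhos then inserts into the C3a–OTf bond to give a cationic arylpalladium that binds the tethered C3=C8 π bond of ate complex 16. ArB then moves from boron to C8 on the alkene face remote from palladium while palladium bonds to C3, and reductive elimination from the resulting six-membered palladacycle forms C3–C3a with retention, which amounts to a 5-exo-trig closure of the cyclopentane ring. The closest known reaction type is the intermolecular palladium-catalysed enantioselective conjunctive cross-coupling of alkenylboron ate complexes with aryl triflates, including its anti-selective form with β-substituted alkenyl boronates; tethering the triflate to the alkene so that a ring closes goes beyond it. C8 is controlled relative to C3 by the E geometry of 13 together with the stereospecific anti addition (this pairing maps onto 3R,8R), and C3 is controlled relative to C2 by the choice of alkene face, because the palladacycle that places the C8 side chain trans to ArC avoids eclipsing that ring and the matched ligand enantiomer adds to this bias. The step needs chemoselectivity for the metallate shift over Suzuki-type transfer: intramolecular transfer of the alkenyl carbon would require a trans-cyclohexene and is excluded by the E tether, which is why the simple pinacol ester suffices, while high dilution holds back the bimolecular version. NaOTf precipitates the bromide left by the lithiation so that palladium stays cationic and π-acidic, and the chelating bisphosphine leaves no free site for β-hydride elimination from C3.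

Step 9
Reactants: 17 hexabenzyl indane boronate
Product: 18 hexabenzyl ether of the target (1R,2S,3R,8R), C8 now a secondary alcohol
Conditions: 30% H2O2, 3 M NaOH, THF, 0 °C to rt
Reagents that add atoms: hydrogen peroxide, OO
Why: Alkaline peroxide oxidation of a secondary boronic ester, in which hydroperoxide adds to boron and C8 migrates from boron to oxygen with retention, so the carbinol forms while ArB is still benzylated and cannot expel the new oxygen by quinone methide formation.

Step 10
Reactants: 18 hexabenzyl alcohol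
Product: 19 (1R,2S,3R)-2-(3,5-dihydroxyphenyl)-3-[(R)-hydroxy(4-hydroxyphenyl)methyl]-1-(4-hydroxyphenyl)-2,3-dihydro-1H-indene-5,7-diol (CNP0214825.1)
Conditions: H2 (1 atm), 10% Pd/C, THF/EtOH 1:1, rt, no acid, stopped at full conversion
Reagents that add atoms: none
Why: Neutral catalytic hydrogenolysis cleaves aryl benzyl ethers much faster than the hindered secondary benzylic C8–O bond, which needs acid to compete (the same selectivity is used when 4-benzyloxyphenyl carbinols of the lignin-model type are debenzylated), so six phenols are released and no stereocentre is touched.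

Compound list
1 | 5,7-dihydroxycoumarin | O=C1C=Cc2c(O)cc(O)cc2O1 | starting material
2 | 5,7-bis(benzyloxy)-2H-chromen-2-one | O=C1C=Cc2c(OCc3ccccc3)cc(OCc3ccccc3)cc2O1 | intermediate
3 | 4-benzyloxyphenylboronic acid | OB(O)c1ccc(OCc2ccccc2)cc1 | starting material
4 | (4R)-5,7-bis(benzyloxy)-4-[4-(benzyloxy)phenyl]chroman-2-one | C(c1ccccc1)Oc1ccc([C@@H]2c3c(OCc4ccccc4)cc(OCc4ccccc4)cc3OC(=O)C2)cc1 | intermediate
5 | 1,3-bis(benzyloxy)-5-bromobenzene | Brc1cc(OCc2ccccc2)cc(OCc2ccccc2)c1 | starting material
6 | lithium enolate of 4 | C(c1ccccc1)Oc1ccc([C@@H]2c3c(OCc4ccccc4)cc(OCc4ccccc4)cc3OC(O[Li])=C2)cc1 | intermediate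
7 | chlorozinc enolate of 4 | C(c1ccccc1)Oc1ccc([C@@H]2c3c(OCc4ccccc4)cc(OCc4ccccc4)cc3OC(O[Zn]Cl)=C2)cc1 | intermediate
8 | (3R,4R)-trans-3,4-diaryl lactone | C(c1ccccc1)Oc1ccc([C@@H]2c3c(OCc4ccccc4)cc(OCc4ccccc4)cc3OC(=O)[C@H]2c2cc(OCc3ccccc3)cc(OCc3ccccc3)c2)cc1 | intermediate
9 | (2R,3R)-phenol–primary alcohol | C(c1ccccc1)Oc1ccc([C@H](c2c(OCc3ccccc3)cc(OCc3ccccc3)cc2O)[C@H](c2cc(OCc3ccccc3)cc(OCc3ccccc3)c2)CO)cc1 | intermediate
10 | aryl triflate primary alcohol | C(c1ccccc1)Oc1ccc([C@H](c2c(OCc3ccccc3)cc(OCc3ccccc3)cc2OS(=O)(=O)C(F)(F)F)[C@H](c2cc(OCc3ccccc3)cc(OCc3ccccc3)c2)CO)cc1 | intermediate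
11 | (2R,3R)-α-aryl aldehyde with aryl triflate | C(c1ccccc1)Oc1ccc([C@H](c2c(OCc3ccccc3)cc(OCc3ccccc3)cc2OS(=O)(=O)C(F)(F)F)[C@H](c2cc(OCc3ccccc3)cc(OCc3ccccc3)c2)C=O)cc1 | intermediate
12 | 2-(dichloromethyl)-4,4,5,5-tetramethyl-1,3,2-dioxaborolane | ClC(Cl)B1OC(C)(C)C(C)(C)O1 | starting material
13 | (1E,3R,4R)-alkenyl pinacol boronate with C1/C2 diad and C3a triflate | C(c1ccccc1)Oc1ccc([C@H](c2c(OCc3ccccc3)cc(OCc3ccccc3)cc2OS(=O)(=O)C(F)(F)F)[C@H](c2cc(OCc3ccccc3)cc(OCc3ccccc3)c2)/C=C/B2OC(C)(C)C(C)(C)O2)cc1 | intermediate
14 | 1-benzyloxy-4-bromobenzene | Brc1ccc(OCc2ccccc2)cc1 | starting material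
15 | 4-benzyloxyphenyllithium | [Li]c1ccc(OCc2ccccc2)cc1 | intermediate
16 | lithium boron ate complex of 13 and 15 | [Li+].C(c1ccccc1)Oc1ccc([C@H](c2c(OCc3ccccc3)cc(OCc3ccccc3)cc2OS(=O)(=O)C(F)(F)F)[C@H](c2cc(OCc3ccccc3)cc(OCc3ccccc3)c2)/C=C/[B-]2(c3ccc(OCc4ccccc4)cc3)OC(C)(C)C(C)(C)O2)cc1 | intermediate
17 | hexabenzyl indane with pinacol boronate on C8 | C(c1ccccc1)Oc1ccc([C@@H]2c3c(OCc4ccccc4)cc(OCc4ccccc4)cc3[C@H]([C@@H](B3OC(C)(C)C(C)(C)O3)c3ccc(OCc4ccccc4)cc3)[C@H]2c2cc(OCc3ccccc3)cc(OCc3ccccc3)c2)cc1 | intermediate
18 | hexabenzyl ether of the target | C(c1ccccc1)Oc1ccc([C@@H]2c3c(OCc4ccccc4)cc(OCc4ccccc4)cc3[C@H]([C@@H](O)c3ccc(OCc4ccccc4)cc3)[C@H]2c2cc(OCc3ccccc3)cc(OCc3ccccc3)c2)cc1 | intermediate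
19 | CNP0214825.1 | Oc1ccc([C@@H]2c3c(O)cc(O)cc3[C@H]([C@@H](O)c3ccc(O)cc3)[C@H]2c2cc(O)cc(O)c2)cc1 | target

Total step count: 10. Longest linear sequence: 10 steps (1 to 19). The lithiation of 14 is part of step 8.

Steps most likely to fail

1. Step 8. Several things may go wrong:
   - ArB may pass directly from boron to palladium in a Suzuki-type biaryl coupling.
   - Alkenyl transfer may occur between two molecules.
   - The arylpalladium may palladate a C–H bond of ring ArA.
   - The aryllithium may attack the sulfonate sulfur.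
   - The two alkene faces may be poorly distinguished.

   The fallback uses known chemistry only, sets out from 13 and returns at 18. Sodium perborate in THF/water oxidises the alkenyl boronate of 13 to the chain-extended aldehyde F1 (C2–CH2–CHO, triflate intact). Addition of 15 at −78 °C gives the carbinol mixture F2, and Dess–Martin oxidation gives the aryl ketone F3. An intramolecular Buchwald–Hartwig ketone α-arylation (Pd2(dba)3, Xantphos, K3PO4, toluene, 90 °C) joins the enolate carbon C3 to C3a and gives the 3-aroylindane F4. C3 in F4 is enolisable, so it settles trans to ArC under the basic conditions. A Corey–Bakshi–Shibata reduction, with the catalyst enantiomer chosen for 8R, then gives 18. Any C8 epimer can be returned to F4 by oxidation.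

2. Step 3. Transmetallation and reductive elimination may be slow at the hindered secondary enolate next to the diarylmethine, and the enolate may meanwhile be lost by ring opening of the aryl ester.

   The fallback brings ArC in as part of the nucleophile. It sets out from 15 (generated from 14 as in step 8) and returns at 8.
   - 2,4,6-Trihydroxybenzaldehyde is dibenzylated (BnBr, K2CO3, DMF; the hydrogen-bonded ortho hydroxyl stays free) to 2,4-bis(benzyloxy)-6-hydroxybenzaldehyde F5.
   - Two equivalents of 15 give the racemic ortho-hydroxybenzhydrol F6, which p-toluenesulfinic acid converts into the sulfone F7.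
   - Aqueous carbonate releases the donor-stabilised ortho-quinone methide F8.
   - In parallel, 3,5-dihydroxyphenylacetic acid is perbenzylated to the benzyl ester F9 and saponified to 3,5-bis(benzyloxy)phenylacetic acid F10.
   - Pivaloyl chloride and i-Pr2NEt turn F10 into the mixed anhydride F11.
   - An isothiourea catalyst (HyperBTM, enantiomer chosen for 4R) converts F11 into its ammonium enolate, which undergoes Michael addition–lactonisation with F8.
   - Equilibration of C3 with DBU then gives 8.

3. Step 2. Insertion of the donor-substituted, peri-encumbered coumarin may be so sluggish that protodeboronation uses up the aryl source.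

   The fallback delivers hydride instead of aryl to C4. It sets out from 2 and 3 and returns at 4. An oxidative Heck coupling (Pd(OAc)2, 1,10-phenanthroline, O2, DMF) gives the 4-arylcoumarin F12. A copper hydride-catalysed asymmetric conjugate reduction (Cu(OAc)2, DTBM-Segphos of the hand that gives 4R, (EtO)2MeSiH, t-BuOH, toluene) then gives 4.

Further compounds
F1 | step 8 | chain-extended aldehyde (C2–CH2–CHO) with aryl triflate | C(c1ccccc1)Oc1ccc([C@H](c2c(OCc3ccccc3)cc(OCc3ccccc3)cc2OS(=O)(=O)C(F)(F)F)[C@H](c2cc(OCc3ccccc3)cc(OCc3ccccc3)c2)CC=O)cc1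
F2 | step 8 | secondary carbinol from F1 and 15 (both C8 epimers) | C(c1ccccc1)Oc1ccc([C@H](c2c(OCc3ccccc3)cc(OCc3ccccc3)cc2OS(=O)(=O)C(F)(F)F)[C@H](c2cc(OCc3ccccc3)cc(OCc3ccccc3)c2)CC(O)c2ccc(OCc3ccccc3)cc2)cc1
F3 | step 8 | 4-benzyloxyphenyl ketone with aryl triflate | C(c1ccccc1)Oc1ccc([C@H](c2c(OCc3ccccc3)cc(OCc3ccccc3)cc2OS(=O)(=O)C(F)(F)F)[C@H](c2cc(OCc3ccccc3)cc(OCc3ccccc3)c2)CC(=O)c2ccc(OCc3ccccc3)cc2)cc1
F4 | step 8 | all-trans 3-(4-benzyloxybenzoyl)indane | C(c1ccccc1)Oc1ccc([C@@H]2c3c(OCc4ccccc4)cc(OCc4ccccc4)cc3[C@H](C(=O)c3ccc(OCc4ccccc4)cc3)[C@H]2c2cc(OCc3ccccc3)cc(OCc3ccccc3)c2)cc1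
F5 | step 3 | 2,4-bis(benzyloxy)-6-hydroxybenzaldehyde | O=Cc1c(O)cc(OCc2ccccc2)cc1OCc1ccccc1
F6 | step 3 | racemic ortho-hydroxybenzhydrol | OC(c1ccc(OCc2ccccc2)cc1)c1c(O)cc(OCc2ccccc2)cc1OCc1ccccc1
F7 | step 3 | racemic 2-[aryl(tosyl)methyl]phenol | Cc1ccc(cc1)S(=O)(=O)C(c1ccc(OCc2ccccc2)cc1)c1c(O)cc(OCc2ccccc2)cc1OCc1ccccc1
F8 | step 3 | ortho-quinone methide | O=C1C=C(OCc2ccccc2)C=C(OCc2ccccc2)C1=Cc1ccc(OCc2ccccc2)cc1
F9 | step 3 | benzyl 3,5-bis(benzyloxy)phenylacetate | O=C(OCc1ccccc1)Cc1cc(OCc2ccccc2)cc(OCc2ccccc2)c1
F10 | step 3 | 3,5-bis(benzyloxy)phenylacetic acid | OC(=O)Cc1cc(OCc2ccccc2)cc(OCc2ccccc2)c1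
F11 | step 3 | pivalic 3,5-bis(benzyloxy)phenylacetic anhydride | CC(C)(C)C(=O)OC(=O)Cc1cc(OCc2ccccc2)cc(OCc2ccccc2)c1
F12 | step 2 | 5,7-bis(benzyloxy)-4-[4-(benzyloxy)phenyl]coumarin | O=C1C=C(c2ccc(OCc3ccccc3)cc2)c2c(OCc3ccccc3)cc(OCc3ccccc3)cc2O1
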